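Ring C is brought in as a quinone. Its C3 hydroxyl oxygen and C6 ether oxygen are para, the oxygen pattern of a 1,4-benzoquinone, so 2,6-dichloro-1,4-benzoquinone serves as ring C: the carbons that become C1 and C5 carry chlorine and lie β to the carbonyl that becomes C3–O. The route rests on disconnecting the two arm ethers (C1–O to ring B, C5–O to ring D). In one operation two molecules of the hindered biaryl phenol 2,2',4,4',6,6'-hexamethoxybiphenyl-3-ol (the methyl-protected A–B and E–D arms) displace both chlorides by addition–elimination. The C3 and C6 oxygens arrive sterically differentiated for the later ring F ether.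

Key step: step 3

Remark: rings A–B and E–D are the two identical biaryl arms, C is the central ring (C1 O–B, C3 OH, C5 O–D, C6 O–F) and F is the trihydroxyphenoxy ring. The target has no stereocentre, and no atropisomers arise because rings A and E are symmetrically substituted.

Step 1
Reactants: 1 2-iodo-1,3,5-trimethoxybenzene (2 equiv)
Product: 2 2,2',4,4',6,6'-hexamethoxybiphenyl
Conditions: activated Cu bronze (4 equiv), neat, 230 °C, Ar
Reagents that add atoms: none
Why: Ullmann homocoupling on zerovalent copper joins the two iodinated carbons only, so the tetra-ortho-methoxy biaryl should form without regioisomers.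

Step 2
Reactants: 2 2,2',4,4',6,6'-hexamethoxybiphenyl
Product: 5 2,2',4,4',6,6'-hexamethoxybiphenyl-3-ol, via aryllithium 3 (not isolated), via lithium aryltrimethoxyborate 4 (not isolated)
Conditions: n-BuLi (0.9 equiv), TMEDA, THF, 0 °C → rt; B(OMe)3, −78 °C → rt; 30% aq H2O2, 0 °C → rt
Reagents that add atoms: hydrogen peroxide, OO
Why: Directed ortho-metalation at a ring CH flanked by two methoxy groups (all four such positions are equivalent), then borylation and peroxide oxidation with 1,2-shift of aryl from boron to oxygen, should give the monophenol, with substoichiometric base limiting double lithiation and unreacted 2 being recycled.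

Step 3
Reactants: 5 2,2',4,4',6,6'-hexamethoxybiphenyl-3-ol (2.2 equiv); 6 2,6-dichloro-1,4-benzoquinone
Product: 8 2,6-bis[(2,2',4,4',6,6'-hexamethoxybiphenyl-3-yl)oxy]-1,4-benzoquinone, via 2-aryloxy-6-chloroquinone 7 (not isolated)
Conditions: Cs2CO3 (2.5 equiv), 4 Å MS, MeCN, −30 °C → rt, Ar, dark
Reagents that add atoms: none
Why: Each caesium phenoxide adds to a chlorine-bearing quinone carbon (future C1 or C5 of ring C), which is the β-carbon of the enone ending at the future C3 carbonyl, and the resulting enolate expels chloride to restore the quinone; the sequence runs twice through monoether 7. The closest known reaction type is the addition–elimination substitution of halogenated benzoquinones and naphthoquinones by phenoxides. No ring closes and no stereocentre is formed; only the C1–O and C5–O ether bonds are made. The step needs ipso substitution to beat conjugate addition at the two CH carbons (C2, C4) and single-electron transfer from the electron-rich phenoxide to the quinone. Addition of an oxygen nucleophile at a CH carbon is reversible, whereas addition at C–Cl is drained by irreversible chloride loss, and a weak heterogeneous base, low temperature and exclusion of light and air should hold back electron transfer. The flat, unhindered and strongly activated sp2 electrophile should let the di-ortho-methoxy phenoxide form these hindered diaryl ethers without a metal, and the first aryloxy group deactivates the product towards further addition.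

Step 4
Reactants: 8 2,6-bis[(2,2',4,4',6,6'-hexamethoxybiphenyl-3-yl)oxy]-1,4-benzoquinone
Product: 10 4-methoxy-2,6-bis[(2,2',4,4',6,6'-hexamethoxybiphenyl-3-yl)oxy]phenol, via hydroquinone 9 (not isolated)
Conditions: Na2S2O4, THF/H2O, rt, Ar; extractive work-up under Ar; crude, MeI (1.05 equiv), K2CO3, degassed acetone, 0 °C → rt
Reagents that add atoms: iodomethane, CI
Why: Dithionite reduction followed by Williamson methylation with one equivalent of MeI should alkylate only the C3 hydroxyl, which is unhindered and the more acidic one (meta to both aryloxy groups), while the C6 hydroxyl is buried between two di-ortho-methoxy aryloxy groups; crude 9 is carried on at once because it reoxidises in air.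

Step 5
Reactants: 11 3,4,5-trimethoxyphenol
Product: 12 2-bromo-3,4,5-trimethoxyphenol
Conditions: NBS (1.0 equiv), CH2Cl2, −78 → 0 °C
Reagents that add atoms: N-bromosuccinimide, O=C1CCC(=O)N1Br
Why: Electrophilic aromatic bromination of the phenol, whose para position is blocked by methoxy and whose two ortho positions are equivalent, should give a single monobromide with one equivalent at low temperature.

Step 6
Reactants: 12 2-bromo-3,4,5-trimethoxyphenol
Product: 15 3,4,5-trimethoxy-2-(trimethylsilyl)phenyl trifluoromethanesulfonate, via aryl trimethylsilyl ether 13 (not isolated), via lithium 2-silylphenoxide 14 (not isolated)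
Conditions: HMDS, THF, 70 °C, evaporate; n-BuLi, THF, −100 → −78 °C; Tf2O, −100 °C → rt
Reagents that add atoms: hexamethyldisilazane, C[Si](C)(C)N[Si](C)(C)C; trifluoromethanesulfonic anhydride, O=S(=O)(OS(=O)(=O)C(F)(F)F)C(F)(F)F
Why: This is the standard o-silylaryl triflate sequence of O-silylation, bromine–lithium exchange, anionic 1,3 O→C silyl shift (retro-Brook rearrangement) and O-triflation of the resulting lithium phenoxide.

Step 7
Reactants: 10 4-methoxy-2,6-bis[(2,2',4,4',6,6'-hexamethoxybiphenyl-3-yl)oxy]phenol; 15 3,4,5-trimethoxy-2-(trimethylsilyl)phenyl trifluoromethanesulfonate (2 equiv)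
Product: 17 5-methoxy-1,3-bis[(2,2',4,4',6,6'-hexamethoxybiphenyl-3-yl)oxy]-2-(3,4,5-trimethoxyphenoxy)benzene (hexadecamethyl ether of the target), via 3,4,5-trimethoxybenzyne 16 (not isolated)
Conditions: CsF (4 equiv), MeCN, rt, Ar
Reagents that add atoms: none
Why: Fluoride-induced 1,2-elimination releases the aryne, a small and very reactive electrophile that the hindered C6 phenoxide can still reach (aryne O-arylation of phenols), and attack at the aryne carbon remote from the adjacent methoxy group, which places the carbanion next to that methoxy before protonation, should give the 3,4,5-trimethoxyphenyl ether only.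

Step 8
Reactants: 17 hexadecamethyl ether of the target
Product: 18 target hexadecaphenol (CNP0279880.0)
Conditions: BBr3 (40 equiv), CH2Cl2, −78 °C → rt, Ar; ice-water quench; Sephadex LH-20 under Ar
Reagents that add atoms: none
Why: Lewis acid ether cleavage with BBr3 removes each methyl group by bromide SN2 attack on the boron-activated methoxy group, while the diaryl ether and biaryl bonds offer no sp3 carbon and should survive.

Compound list
1 | 2-iodo-1,3,5-trimethoxybenzene | COc1cc(OC)c(I)c(OC)c1 | starting material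
2 | 2,2',4,4',6,6'-hexamethoxybiphenyl | COc1cc(OC)c(-c2c(OC)cc(OC)cc2OC)c(OC)c1 | intermediate
3 | (2,2',4,4',6,6'-hexamethoxybiphenyl-3-yl)lithium | [Li]c1c(OC)cc(OC)c(-c2c(OC)cc(OC)cc2OC)c1OC | intermediate
4 | lithium trimethoxy(2,2',4,4',6,6'-hexamethoxybiphenyl-3-yl)borate | CO[B-](OC)(OC)c1c(OC)cc(OC)c(-c2c(OC)cc(OC)cc2OC)c1OC.[Li+] | intermediate
5 | 2,2',4,4',6,6'-hexamethoxybiphenyl-3-ol | Oc1c(OC)cc(OC)c(-c2c(OC)cc(OC)cc2OC)c1OC | intermediate
6 | 2,6-dichloro-1,4-benzoquinone | O=C1C=C(Cl)C(=O)C(Cl)=C1 | starting material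
7 | 2-chloro-6-[(2,2',4,4',6,6'-hexamethoxybiphenyl-3-yl)oxy]-1,4-benzoquinone | O=C1C=C(Cl)C(=O)C(Oc2c(OC)cc(OC)c(-c3c(OC)cc(OC)cc3OC)c2OC)=C1 | intermediate
8 | 2,6-bis[(2,2',4,4',6,6'-hexamethoxybiphenyl-3-yl)oxy]-1,4-benzoquinone | O=C1C=C(Oc2c(OC)cc(OC)c(-c3c(OC)cc(OC)cc3OC)c2OC)C(=O)C(Oc2c(OC)cc(OC)c(-c3c(OC)cc(OC)cc3OC)c2OC)=C1 | intermediate
9 | 2,6-bis[(2,2',4,4',6,6'-hexamethoxybiphenyl-3-yl)oxy]benzene-1,4-diol | Oc1cc(Oc2c(OC)cc(OC)c(-c3c(OC)cc(OC)cc3OC)c2OC)c(O)c(Oc2c(OC)cc(OC)c(-c3c(OC)cc(OC)cc3OC)c2OC)c1 | intermediate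
10 | 4-methoxy-2,6-bis[(2,2',4,4',6,6'-hexamethoxybiphenyl-3-yl)oxy]phenol | COc1cc(Oc2c(OC)cc(OC)c(-c3c(OC)cc(OC)cc3OC)c2OC)c(O)c(Oc2c(OC)cc(OC)c(-c3c(OC)cc(OC)cc3OC)c2OC)c1 | intermediate
11 | 3,4,5-trimethoxyphenol | COc1cc(O)cc(OC)c1OC | starting material
12 | 2-bromo-3,4,5-trimethoxyphenol | COc1cc(O)c(Br)c(OC)c1OC | intermediate
13 | (2-bromo-3,4,5-trimethoxyphenoxy)trimethylsilane | COc1cc(O[Si](C)(C)C)c(Br)c(OC)c1OC | intermediate
14 | lithium 3,4,5-trimethoxy-2-(trimethylsilyl)phenoxide | COc1cc([O-])c([Si](C)(C)C)c(OC)c1OC.[Li+] | intermediate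
15 | 3,4,5-trimethoxy-2-(trimethylsilyl)phenyl trifluoromethanesulfonate | COc1cc(OS(=O)(=O)C(F)(F)F)c([Si](C)(C)C)c(OC)c1OC | intermediate
16 | 3,4,5-trimethoxybenzyne (1,2-didehydro-3,4,5-trimethoxybenzene) | COC1=CC#CC(OC)=C1OC | intermediate
17 | 5-methoxy-1,3-bis[(2,2',4,4',6,6'-hexamethoxybiphenyl-3-yl)oxy]-2-(3,4,5-trimethoxyphenoxy)benzene | COc1cc(Oc2c(OC)cc(OC)c(-c3c(OC)cc(OC)cc3OC)c2OC)c(Oc2cc(OC)c(OC)c(OC)c2)c(Oc2c(OC)cc(OC)c(-c3c(OC)cc(OC)cc3OC)c2OC)c1 | intermediate
18 | target: 5-hydroxy-1,3-bis[(2,2',4,4',6,6'-hexahydroxybiphenyl-3-yl)oxy]-2-(3,4,5-trihydroxyphenoxy)benzene | Oc1cc(O)c(-c2c(O)cc(O)c(Oc3cc(O)cc(Oc4c(O)cc(O)c(-c5c(O)cc(O)cc5O)c4O)c3Oc3cc(O)c(O)c(O)c3)c2O)c(O)c1 | target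

Total step count: 8. Longest linear sequence: 6 steps (steps 1, 2, 3, 4, 7 and 8, from 1 to 18); steps 5 and 6 form the ring F branch.

Steps most likely to fail

Step 3 (key step). Electron transfer from the electron-rich phenoxide to the oxidising quinone, or conjugate addition at the CH carbons, may outrun chloride displacement, and the second displacement may stall on the deactivated monoether. The fallback sets out from 5 and introduces ring C as an aldehyde. Double SNAr of 5 (2.2 equiv) on commercial 2,6-difluoro-4-methoxybenzaldehyde (COc1cc(F)c(C=O)c(F)c1; K2CO3, DMF, 110 °C; both fluorides ortho to the formyl group) should give 2,6-bis[(2,2',4,4',6,6'-hexamethoxybiphenyl-3-yl)oxy]-4-methoxybenzaldehyde F1. Baeyer–Villiger oxidation (mCPBA, NaHCO3, CH2Cl2, 0 °C → rt) should give the aryl formate F2, and methanolysis (catalytic K2CO3, MeOH, rt) returns to the route at 10, bypassing 8 and 9.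

Step 7. The aryne may be consumed by fluoride, adventitious water or the electron-rich methoxyarene rings faster than the buried C6 phenoxide traps it. The fallback sets out from 10 and uses a Chan–Lam coupling with commercial (3,4,5-trimethoxyphenyl)boronic acid (Cu(OAc)2, pyridine, 4 Å MS, CH2Cl2, air, rt), an oxidative copper-mediated O-arylation that tolerates di-ortho-substituted phenols. It comes back to the route at 17 directly, so this fallback adds no new compound (F0).

Step 8. Cleavage of the sixteen ethers may stop part-way, and the free hexadecaphenol may oxidise during isolation. The fallback sets out from 17: the crude product of the BBr3 treatment would be peracetylated (Ac2O, pyridine, DMAP, rt) to the hexadecaacetate of the target F3. This derivative is air-stable and can be chromatographed, so under-demethylated material can be separated and resubmitted. Acid methanolysis (HCl generated from AcCl in degassed MeOH, rt) then comes back to the route at 18.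

Further compounds
F1 | step 3 | 2,6-bis[(2,2',4,4',6,6'-hexamethoxybiphenyl-3-yl)oxy]-4-methoxybenzaldehyde | COc1cc(Oc2c(OC)cc(OC)c(-c3c(OC)cc(OC)cc3OC)c2OC)c(C=O)c(Oc2c(OC)cc(OC)c(-c3c(OC)cc(OC)cc3OC)c2OC)c1
F2 | step 3 | 2,6-bis[(2,2',4,4',6,6'-hexamethoxybiphenyl-3-yl)oxy]-4-methoxyphenyl formate | COc1cc(Oc2c(OC)cc(OC)c(-c3c(OC)cc(OC)cc3OC)c2OC)c(OC=O)c(Oc2c(OC)cc(OC)c(-c3c(OC)cc(OC)cc3OC)c2OC)c1
F0 | step 7 | none | none
F3 | step 8 | hexadecaacetate of the target | CC(=O)Oc1cc(OC(C)=O)c(-c2c(OC(C)=O)cc(OC(C)=O)c(Oc3cc(OC(C)=O)cc(Oc4c(OC(C)=O)cc(OC(C)=O)c(-c5c(OC(C)=O)cc(OC(C)=O)cc5OC(C)=O)c4OC(C)=O)c3Oc3cc(OC(C)=O)c(OC(C)=O)c(OC(C)=O)c3)c2OC(C)=O)c(OC(C)=O)c1
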